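(Readings and results come from a simulation from invented constants; noise was put on by code.)

How much target stands in this flask at 8.0 d, and which move at that moment adds most?

the same everywhere: substrate 0.050 M; free catalyst 0.5 mol%

|  | reagent | remark | time |
|---|---|---|---|
| beta | 1.2 equiv | the very flask that is asked about, followed so far |  |
| theta | 2.4 equiv | run made earlier |  |
| flask | 1.20 equiv |  | 8.0 d |

- beta (time / d: target / %, substrate / %): 1.67: 23, 48; 3.00: 27, 43; 5.00: 24, 44; 6.00: 25, 46
- theta (time / h: target / %, substrate / %): 10.0: 38, 37; 20.0: 36, 27; 30.0: 35, 25; 40.0: 37, 24

(each reading ± 1.5 percentage points)

- dusk: at 8.0 d add free catalyst, 100% of the amount charged, then wait 8.0 d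
- autumn: at 8.0 d take out 90% of the target then present, then wait 8.0 d
- noon: at 8.0 d add reagent, 50.0% of the amount charged, then wait 8.0 d
- spring: change nothing and wait 8.0 d more

* target, in percent of the substrate first charged, at 8.0 d
* which option adds most target ("none" when 2 percentage points or less is all one gets) (dusk / autumn / noon / spring / none)
* target present, with what was taken out counted in, in percent of the substrate first charged, after dusk
* target present, with what was taken out counted in, in percent of the substrate first charged, after noon

- target taken out counts as made
- additions bring no volume worth counting

1. Beta is the flask itself, and theta is its neighbour with twice the reagent. Beta reads flat from 3.00 d and theta from 20.0 h, yet on those flat readings beta holds 25.3% target and theta 36.0%.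

2. I look at the substrate gone on the same readings: 55.7% in beta and 74.7% in theta.

3. Target divided by substrate gone reads 45.5% in beta and 48.2% in theta, about the same. So theta ends higher because more substrate has gone, while the split stays put.

4. Pooling both runs gives the target share, the selectivity of this stall, of 47.1%.

5. My reckoning for the flask is this share times beta's substrate gone, which gives 26.2%. I leave open whether a flat line means balance or a stopped catalyst.

6. The forecast says 25% now, 25% after dusk, 32% after noon, and autumn as best. It judges that “Catalyst death fits poorly”.

The flask gives 25.1%, and autumn is best, adding 12 percentage points; dusk gives 25.9%, and noon gives 25.1% against the forecast's 32%. At 8.00 d, free catalyst stands at 0% of its charge.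

    substrate + reagent + free catalyst ⇌ target + free catalyst, rate k1*[substrate]*[reagent]*[free catalyst] forward; the back reaction follows from the equilibrium constant (K = 65.0 /M, k = 6600 /M²/h)
    free catalyst → spent catalyst (k = 0.0600 /h)
    2 reagent → self-condensation product (k = 0.130 /M/h)
    target ⇌ isomer of the product (K = 1.20, k = 0.120 /h)

The share times the 55.3% of substrate gone in this flask gives 26.0%. In the neighbouring flask with 2.00 equiv of reagent, 71.9% of the substrate is gone, so the share gives 33.8%, and that flask holds 32.7%.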